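**Retrosynthetic overview**
1. The (E)-C1'=C2' alkene is cut by cross-metathesis into vinyl lactone 17 and (3S,4S)-pent-1-ene-3,4-diyl diacetate 22.
2. 17 comes from the cis-5-hydroxy-6-(dioxolanyl) lactone 13 by tigloylation and conversion of the glyceraldehyde-derived diol into the vinyl group.
3. Key disconnection: the dihydropyranone (the only ring, formed in step 3) comes from the furan ring of carbinol 8 by [4+2] cycloaddition of singlet oxygen and collapse of the endoperoxide to the pyranone, followed by lactol-to-lactone oxidation and ketone reduction.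
4. 8 comes from furan and (S)-glyceraldehyde acetonide 4 (from L-gulonolactone acetonide 1); 22 comes from ethyl (S)-O-benzyl-lactate 18 by chelation-controlled vinyl addition.
5. Stereocentres: C6 is set by the dioxolane centre of 4 (Felkin–Anh), C5 by C6 (Luche reduction), C4' is bought in lactate, C3' is set by C4' (Cram chelate).

Assumption: 1, 14 and 18 are bought as catalogue compounds; the lactone is numbered O1, C2(=O) to C6 and the side chain C1' to C5'.

**Step 1**
Reactants: 1 5,6-O-isopropylidene-L-gulono-1,4-lactone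
Product: 4 (4S)-2,2-dimethyl-1,3-dioxolane-4-carbaldehyde, via glyoxylate ester 2 (not isolated), via hydroxy aldehyde 3 (not isolated)
Conditions: NaIO4 (2.1 equiv), H2O, pH 5.5 (NaOH), 0 °C → rt
Reagents that add atoms: none
Why: Periodate (Malaprade) glycol cleavage of the cis-2,3-diol, hydrolysis of the activated glyoxylate ester and a second cleavage of the α-hydroxy aldehyde excise C1–C3 of the sugar, so C5 of L-gulonolactone survives unchanged as the (S)-centre of the aldehyde.

**Step 2**
Reactants: 4 (4S)-2,2-dimethyl-1,3-dioxolane-4-carbaldehyde; 5 furan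
Product: 8 (S)-[(4S)-2,2-dimethyl-1,3-dioxolan-4-yl](furan-2-yl)methanol, via 2-furyllithium 6 (not isolated), via 2-furylzinc bromide 7 (not isolated)
Conditions: 5 (1.5 equiv), n-BuLi, THF, 0 °C; ZnBr2, 0 °C; then 4, −20 → 0 °C; H2O
Reagents that add atoms: none
Why: Lithiation of furan at C2, transmetallation to zinc and 1,2-addition to the α-alkoxy aldehyde follow the Felkin–Anh model (anti addition, expected to be strongly anti-selective for this organozinc), so the bought dioxolane centre fixes the new carbinol centre as (S), the future C6 of the lactone.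

**Step 3 (key step)**
Reactants: 8 (S)-[(4S)-2,2-dimethyl-1,3-dioxolan-4-yl](furan-2-yl)methanol
Product: 11 (2S)-2-[(4S)-2,2-dimethyl-1,3-dioxolan-4-yl]-6-hydroxy-2H-pyran-3(6H)-one, via furan endoperoxide 9 (not isolated), via hydroperoxy pyranone 10 (not isolated)
Conditions: O2, hν (visible), tetraphenylporphyrin (1 mol%), CH2Cl2, −78 °C; then Me2S, −78 °C → rt
Reagents that add atoms: dioxygen, O=O
Why: Singlet oxygen adds across C2 and C5 of the furan (the diene) in a [4+2] cycloaddition, the endoperoxide is opened by the neighbouring carbinol oxygen to the six-membered hydroperoxy pyranone (Achmatowicz-type ring expansion), Me2S reduces OOH to OH, and the carbinol stereocentre, which becomes C6 of the lactone, is not touched.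

**Step 4**
Reactants: 11 (2S)-2-[(4S)-2,2-dimethyl-1,3-dioxolan-4-yl]-6-hydroxy-2H-pyran-3(6H)-one
Product: 12 (6S)-6-[(4S)-2,2-dimethyl-1,3-dioxolan-4-yl]-2H-pyran-2,5(6H)-dione
Conditions: Dess–Martin periodinane, CH2Cl2, 0 °C → rt
Reagents that add atoms: none
Why: Dess–Martin oxidation converts the lactol (cyclic hemiacetal) into the lactone under non-basic conditions, which matters because the C6–H of ene-dione 12 is acidic and base would epimerise it or aromatise the ring to a 5-hydroxy-2-pyranone.

**Step 5**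
Reactants: 12 (6S)-6-[(4S)-2,2-dimethyl-1,3-dioxolan-4-yl]-2H-pyran-2,5(6H)-dione
Product: 13 (5S,6R)-6-[(4S)-2,2-dimethyl-1,3-dioxolan-4-yl]-5-hydroxy-5,6-dihydro-2H-pyran-2-one
Conditions: NaBH4, CeCl3·7H2O, MeOH–CH2Cl2, −78 °C
Reagents that add atoms: none
Why: Luche reduction: the cerium-activated ketone is reduced 1,2 in preference to the conjugated lactone, and hydride enters anti to the bulky C6 substituent of the nearly planar ring, which sets C5 as (S), cis to the C6 substituent.

**Step 6**
Reactants: 13 (5S,6R)-6-[(4S)-2,2-dimethyl-1,3-dioxolan-4-yl]-5-hydroxy-5,6-dihydro-2H-pyran-2-one; 14 (2E)-2-methylbut-2-enoyl chloride (tigloyl chloride)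
Product: 15 (2R,3S)-2-[(4S)-2,2-dimethyl-1,3-dioxolan-4-yl]-6-oxo-3,6-dihydro-2H-pyran-3-yl (2E)-2-methylbut-2-enoate
Conditions: 14, pyridine, DMAP (cat.), CH2Cl2, 0 °C
Reagents that add atoms: none
Why: DMAP-catalysed O-acylation of the single free hydroxyl with the acid chloride proceeds with retention at C5 and installs the tiglate.

**Step 7**
Reactants: 15 (2R,3S)-2-[(4S)-2,2-dimethyl-1,3-dioxolan-4-yl]-6-oxo-3,6-dihydro-2H-pyran-3-yl (2E)-2-methylbut-2-enoate
Product: 16 (2S,3S)-2-[(1S)-1,2-dihydroxyethyl]-6-oxo-3,6-dihydro-2H-pyran-3-yl (2E)-2-methylbut-2-enoate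
Conditions: TFA–H2O (9:1), 0 °C
Reagents that add atoms: none
Why: Acid-catalysed hydrolysis of the isopropylidene acetal frees the side-chain diol while the lactone, the allylic tiglate and both ring stereocentres are stable to cold aqueous acid.

**Step 8**
Reactants: 16 (2S,3S)-2-[(1S)-1,2-dihydroxyethyl]-6-oxo-3,6-dihydro-2H-pyran-3-yl (2E)-2-methylbut-2-enoate
Product: 17 (2S,3S)-2-ethenyl-6-oxo-3,6-dihydro-2H-pyran-3-yl (2E)-2-methylbut-2-enoate
Conditions: PPh3, I2, imidazole, toluene, 80 °C
Reagents that add atoms: none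
Why: Garegg–Samuelsson olefination: both hydroxyls are activated by the phosphine–iodine reagent and iodide-induced reductive elimination of the doubly activated vicinal diol gives the terminal alkene, removing the now superfluous glyceraldehyde stereocentre without touching C5 or C6.

**Step 9**
Reactants: 18 ethyl (2S)-2-(benzyloxy)propanoate
Product: 19 (2S)-2-(benzyloxy)propanal
Conditions: i-Bu2AlH (1.05 equiv), CH2Cl2, −78 °C; then aq. potassium sodium tartrate
Reagents that add atoms: none
Why: Partial reduction of the ester with one equivalent of i-Bu2AlH at −78 °C stops at the aldehyde oxidation level, and the non-basic conditions leave the α-stereocentre bought in lactate intact.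

**Step 10**
Reactants: 19 (2S)-2-(benzyloxy)propanal
Product: 20 (3S,4S)-4-(benzyloxy)pent-1-en-3-ol
Conditions: MgBr2·OEt2, CH2Cl2, −78 °C; then CH2=CHMgBr (THF), −78 °C; H2O
Reagents that add atoms: vinylmagnesium bromide, C=C[Mg]Br
Why: Cram-chelate-controlled Grignard addition: magnesium bridges the carbonyl and benzyloxy oxygens and the vinyl group attacks the face opposite the methyl group, giving the syn (3S,4S) alcohol, the minor anti isomer being removed by chromatography.

**Step 11**
Reactants: 20 (3S,4S)-4-(benzyloxy)pent-1-en-3-ol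
Product: 21 (3S,4S)-pent-1-ene-3,4-diol
Conditions: Na, NH3 (l), THF, −78 °C; then NH4Cl
Reagents that add atoms: none
Why: Dissolving-metal (Birch-type) hydrogenolysis cleaves the benzylic C–O bond while the isolated terminal alkene and the allylic C–O bond of the alkoxide are inert, so both stereocentres are retained.

**Step 12**
Reactants: 21 (3S,4S)-pent-1-ene-3,4-diol
Product: 22 (3S,4S)-pent-1-ene-3,4-diyl diacetate
Conditions: Ac2O, pyridine, DMAP (cat.), CH2Cl2, rt
Reagents that add atoms: acetic anhydride, CC(=O)OC(C)=O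
Why: Exhaustive DMAP-catalysed acetylation of both secondary hydroxyls with retention of configuration.

**Step 13**
Reactants: 17 (2S,3S)-2-ethenyl-6-oxo-3,6-dihydro-2H-pyran-3-yl (2E)-2-methylbut-2-enoate; 22 (3S,4S)-pent-1-ene-3,4-diyl diacetate
Product: 23 (2S,3S)-2-[(1E,3S,4S)-3,4-bis(acetyloxy)pent-1-en-1-yl]-6-oxo-3,6-dihydro-2H-pyran-3-yl (2E)-2-methylbut-2-enoate
Conditions: 22 (3 equiv), second-generation Grubbs catalyst RuCl2(=CHPh)(PCy3)(H2IMes) (10 mol%), CH2Cl2, 40 °C
Reagents that add atoms: none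
Why: Olefin cross-metathesis between two monosubstituted alkenes with loss of ethylene gives the thermodynamically preferred (E)-1,2-disubstituted alkene, while the trisubstituted tiglate alkene and the conjugated ring alkene do not react and no stereocentre is affected.

**Compound list**
1 | 5,6-O-isopropylidene-L-gulono-1,4-lactone | CC1(C)OC[C@@H]([C@@H]2[C@@H]([C@@H](C(=O)O2)O)O)O1 | starting material
2 | (1R)-1-[(4S)-2,2-dimethyl-1,3-dioxolan-4-yl]-2-oxoethyl oxoacetate (glyoxylate ester) | O=CC(=O)O[C@@H](C=O)[C@@H]1COC(C)(C)O1 | intermediate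
3 | (2R)-2-[(4S)-2,2-dimethyl-1,3-dioxolan-4-yl]-2-hydroxyacetaldehyde (3,4-O-isopropylidene-L-threose) | O=C[C@H](O)[C@@H]1COC(C)(C)O1 | intermediate
4 | (4S)-2,2-dimethyl-1,3-dioxolane-4-carbaldehyde ((S)-glyceraldehyde acetonide) | O=C[C@@H]1COC(C)(C)O1 | intermediate
5 | furan | c1ccoc1 | starting material
6 | 2-furyllithium | [Li]c1ccco1 | intermediate
7 | 2-furylzinc bromide | Br[Zn]c1ccco1 | intermediate
8 | (S)-[(4S)-2,2-dimethyl-1,3-dioxolan-4-yl](furan-2-yl)methanol (anti adduct) | O[C@H](c1ccco1)[C@@H]2COC(C)(C)O2 | intermediate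
9 | (S)-[(4S)-2,2-dimethyl-1,3-dioxolan-4-yl](2,3,7-trioxabicyclo[2.2.1]hept-5-en-1-yl)methanol (furan endoperoxide, bridgeheads unassigned) | O[C@H](C12C=CC(OO1)O2)[C@@H]3COC(C)(C)O3 | intermediate
10 | (2S)-2-[(4S)-2,2-dimethyl-1,3-dioxolan-4-yl]-6-hydroperoxy-2H-pyran-3(6H)-one (anomer mixture) | OOC1C=CC(=O)[C@@H](O1)[C@@H]2COC(C)(C)O2 | intermediate
11 | (2S)-2-[(4S)-2,2-dimethyl-1,3-dioxolan-4-yl]-6-hydroxy-2H-pyran-3(6H)-one (anomer mixture) | OC1C=CC(=O)[C@@H](O1)[C@@H]2COC(C)(C)O2 | intermediate
12 | (6S)-6-[(4S)-2,2-dimethyl-1,3-dioxolan-4-yl]-2H-pyran-2,5(6H)-dione | O=C1C=CC(=O)[C@@H](O1)[C@@H]2COC(C)(C)O2 | intermediate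
13 | (5S,6R)-6-[(4S)-2,2-dimethyl-1,3-dioxolan-4-yl]-5-hydroxy-5,6-dihydro-2H-pyran-2-one (5,6-cis) | O=C1C=C[C@H](O)[C@@H](O1)[C@@H]2COC(C)(C)O2 | intermediate
14 | (2E)-2-methylbut-2-enoyl chloride (tigloyl chloride) | C/C=C(\C)C(Cl)=O | starting material
15 | (2R,3S)-2-[(4S)-2,2-dimethyl-1,3-dioxolan-4-yl]-6-oxo-3,6-dihydro-2H-pyran-3-yl (2E)-2-methylbut-2-enoate | C/C=C(\C)C(=O)O[C@H]1C=CC(=O)O[C@H]1[C@@H]2COC(C)(C)O2 | intermediate
16 | (2S,3S)-2-[(1S)-1,2-dihydroxyethyl]-6-oxo-3,6-dihydro-2H-pyran-3-yl (2E)-2-methylbut-2-enoate | C/C=C(\C)C(=O)O[C@H]1C=CC(=O)O[C@H]1[C@@H](O)CO | intermediate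
17 | (2S,3S)-2-ethenyl-6-oxo-3,6-dihydro-2H-pyran-3-yl (2E)-2-methylbut-2-enoate | C/C=C(\C)C(=O)O[C@H]1C=CC(=O)O[C@H]1C=C | intermediate
18 | ethyl (2S)-2-(benzyloxy)propanoate | CCOC(=O)[C@H](C)OCc1ccccc1 | starting material
19 | (2S)-2-(benzyloxy)propanal | O=C[C@H](C)OCc1ccccc1 | intermediate
20 | (3S,4S)-4-(benzyloxy)pent-1-en-3-ol | C=C[C@H](O)[C@H](C)OCc1ccccc1 | intermediate
21 | (3S,4S)-pent-1-ene-3,4-diol | C=C[C@H](O)[C@H](C)O | intermediate
22 | (3S,4S)-pent-1-ene-3,4-diyl diacetate | C=C[C@H](OC(C)=O)[C@H](C)OC(C)=O | intermediate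
23 | (2S,3S)-2-[(1E,3S,4S)-3,4-bis(acetyloxy)pent-1-en-1-yl]-6-oxo-3,6-dihydro-2H-pyran-3-yl (2E)-2-methylbut-2-enoate (CNP0271997.1) | C/C=C(\C)C(=O)O[C@H]1C=CC(=O)O[C@H]1/C=C/[C@H](OC(C)=O)[C@H](C)OC(C)=O | target

The CIP label at the ring carbon bearing the side chain is R in 13 and 15 and S in 16, 17 and 23 only because substituent priorities change; the geometry is the same throughout.

**Totals**
Total step count: 13. Longest linear sequence: 9 (steps 1 to 8, then 13); the side-chain branch is steps 9 to 12.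

**Steps most likely to fail, with fallbacks**

Step 2 (facial selectivity of the furyl addition). If the anti:syn ratio is poor, the selectivity is moved from the C–C bond formation to a reduction. The fallback sets out from 8 (as the epimer mixture) and comes back to 8. The mixture is oxidised at the activated furyl carbinol with MnO2 in CH2Cl2 to the ketone [(4S)-2,2-dimethyl-1,3-dioxolan-4-yl](furan-2-yl)methanone F1. F1 is then reduced with Zn(BH4)2 in Et2O at −30 °C; zinc chelates the ketone and the α-oxygen of the dioxolane, and hydride delivery on the open face of the chelate gives the anti alcohol 8.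

Step 5 (diastereoselectivity of the reduction of the labile ene-dione 12). The fallback sets out from 12 and comes back at 15, by-passing step 6 for the wrong isomer. Any 5,6-trans alcohol formed in the reduction, (5R,6R)-6-[(4S)-2,2-dimethyl-1,3-dioxolan-4-yl]-5-hydroxy-5,6-dihydro-2H-pyran-2-one F2, is separated and esterified under Mitsunobu conditions with tiglic acid (PPh3, DIAD, THF, 0 °C). The SN2 displacement inverts C5 and gives the cis tiglate 15 directly, so stereocontrol is moved from hydride delivery to an invertive esterification.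

Step 8 (diol-to-alkene conversion on a heat- and nucleophile-sensitive acyloxy lactone). The fallback sets out from 16 and comes back at 17 by a Corey–Winter olefination. 16 is heated with 1,1'-thiocarbonyldiimidazole in toluene at 80 °C to give the cyclic thionocarbonate (2R,3S)-6-oxo-2-[(4S)-2-thioxo-1,3-dioxolan-4-yl]-3,6-dihydro-2H-pyran-3-yl (2E)-2-methylbut-2-enoate F3. F3 is then heated in P(OMe)3 at 110 °C; desulfurisation and loss of CO2 from the carbene give the terminal alkene 17 by a stereospecific syn-elimination that involves neither iodine nor a nucleophilic phosphine.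

**Further compounds**
F1 | step 2 | [(4S)-2,2-dimethyl-1,3-dioxolan-4-yl](furan-2-yl)methanone | O=C(c1ccco1)[C@@H]2COC(C)(C)O2
F2 | step 5 | (5R,6R)-6-[(4S)-2,2-dimethyl-1,3-dioxolan-4-yl]-5-hydroxy-5,6-dihydro-2H-pyran-2-one (5,6-trans) | O=C1C=C[C@@H](O)[C@@H](O1)[C@@H]2COC(C)(C)O2
F3 | step 8 | (2R,3S)-6-oxo-2-[(4S)-2-thioxo-1,3-dioxolan-4-yl]-3,6-dihydro-2H-pyran-3-yl (2E)-2-methylbut-2-enoate | C/C=C(\C)C(=O)O[C@H]1C=CC(=O)O[C@H]1[C@@H]2COC(=S)O2
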